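**Retrosynthetic overview**

1. Target 19 ⇐ phenol 17 by para C–O oxygenation (Teuber oxidation, then dithionite). The arene is bought intact as boronic acid 14, so no ring is built in the route.
2. 17 ⇐ sulfone 15 by C–O oxidative desulfonylation. The C5 sulfone first joins C4–C5 (alkylation with chloro acetate 11), then survives the C1–aryl coupling with 14.
3. C13–O stereocentre ⇐ enantioselective palladium-catalysed 1,3-acetoxy shift of the achiral tertiary allylic acetate 8 (key step, sets 13R).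
4. 8 ⇐ allylic bromide 5 + alkyne acetate 6 (hydrozirconation, allyl–alkenyl coupling, C12–C13). 5 ⇐ nerol 1 (supplies the 6Z alkene) via sulfone 3 and SeO2 hydroxylation of the E-methyl (C12).

Assumption: locants C1–C16 are those of the target side chain; step 5 is drawn with the palladacycle hand that gives 13R (both hands are on sale, fixed in a first small run); 11 is used as the pure E isomer.

**Route**

Step 1
Reactants: 1 nerol [(2Z)-3,7-dimethylocta-2,6-dien-1-ol]
Product: 3 neryl phenyl sulfone [(2Z)-3,7-dimethylocta-2,6-dien-1-yl phenyl sulfone], via neryl bromide 2 (not isolated)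
Conditions: PBr3 (0.4 equiv), Et2O, −10 °C; then PhSO2Na, DMF, 0 °C to rt
Reagents that add atoms: sodium benzenesulfinate, [Na+].[O-]S(=O)c1ccccc1
Why: Cold PBr3 bromination of the allylic alcohol followed by SN2 S-alkylation of the sulfinate gives the allylic sulfone with the Z-alkene of nerol intact.

Step 2
Reactants: 3 neryl phenyl sulfone
Product: 4 (2E,6Z)-2,6-dimethyl-8-(phenylsulfonyl)octa-2,6-dien-1-ol
Conditions: SeO2 (0.2 equiv), tBuOOH (2.5 equiv), salicylic acid (0.1 equiv), CH2Cl2, 0 °C to rt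
Reagents that add atoms: tert-butyl hydroperoxide, CC(C)(C)OO (oxygen source, relayed through catalytic SeO2, O=[Se]=O)
Why: Riley-type allylic oxidation (ene reaction then [2,3]-sigmatropic shift) hydroxylates the E-methyl of the electron-rich terminal alkene, while the alkene next to the sulfonylmethyl group is deactivated.

Step 3
Reactants: 4 (2E,6Z)-2,6-dimethyl-8-(phenylsulfonyl)octa-2,6-dien-1-ol
Product: 5 [(2Z,6E)-8-bromo-3,7-dimethylocta-2,6-dien-1-yl]sulfonylbenzene
Conditions: CBr4, PPh3, CH2Cl2, 0 °C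
Reagents that add atoms: carbon tetrabromide, BrC(Br)(Br)Br
Why: The Appel reaction turns the primary allylic alcohol into the bromide without allylic shift or loss of alkene geometry.

Step 4
Reactants: 5 [(2Z,6E)-8-bromo-3,7-dimethylocta-2,6-dien-1-yl]sulfonylbenzene; 6 2-methylbut-3-yn-2-yl acetate
Product: 8 (3E,6E,10Z)-2,6,10-trimethyl-12-(phenylsulfonyl)dodeca-3,6,10-trien-2-yl acetate, via alkenylzirconocene chloride 7 (not isolated)
Conditions: 6 (1.3 equiv), Cp2Zr(H)Cl (1.3 equiv), THF, rt, 30 min; then 5, Pd(PPh3)4 (5 mol %), rt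
Reagents that add atoms: none
Why: Syn hydrozirconation of the terminal alkyne gives the E-alkenylzirconocene, which undergoes a zerovalent-palladium-catalysed Negishi-type coupling at the primary terminus of the allylic bromide with both alkene geometries kept.

Step 5
Reactants: 8 (3E,6E,10Z)-2,6,10-trimethyl-12-(phenylsulfonyl)dodeca-3,6,10-trien-2-yl acetate
Product: 9 (4R,6E,10Z)-2,6,10-trimethyl-12-(phenylsulfonyl)dodeca-2,6,10-trien-4-yl acetate
Conditions: [Pd(μ-O2CCF3){κ2C,N-(η5-C5H3-(4-iPr-4,5-dihydrooxazol-2-yl))Co(η4-C4Ph4)}]2 (5 mol %, from the μ-Cl dimer and AgO2CCF3), CH2Cl2, 4 Å MS, 30 °C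
Reagents that add atoms: none
Why: Proposed new method: an enantioselective divalent-palladium-catalysed 1,3-acetoxy shift of a prochiral tertiary E-allylic acetate, in which the planar-chiral palladacycle binds one face of the C13=C14 alkene, the acetate carbonyl oxygen adds anti at C13 to give a six-membered 1,3-dioxan-2-ylium σ-alkylpalladium species, and anti loss of palladium with C15–O cleavage releases the 13R secondary acetate and the trisubstituted C14=C15 alkene, which no longer binds palladium, so the shift is irreversible and the new C–O stereocentre is not eroded; the closest known reactions are the racemic PdCl2(MeCN)2-catalysed [3,3] allylic acetate transposition (cyclisation-induced rearrangement) and the enantioselective palladacycle-catalysed allylic trichloroacetimidate rearrangement (Overman rearrangement) and SN2' allylic esterification.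

Step 6
Reactants: 9 (4R,6E,10Z)-2,6,10-trimethyl-12-(phenylsulfonyl)dodeca-2,6,10-trien-4-yl acetate
Product: 10 (4R,6E,10Z)-2,6,10-trimethyl-12-(phenylsulfonyl)dodeca-2,6,10-trien-4-ol
Conditions: K2CO3 (0.3 equiv), MeOH, 0 °C to rt
Reagents that add atoms: none
Why: Base-catalysed transesterification cleaves the acyl–oxygen bond only, so the C13–O bond and its R configuration are untouched.

Step 7
Reactants: 10 (4R,6E,10Z)-2,6,10-trimethyl-12-(phenylsulfonyl)dodeca-2,6,10-trien-4-ol; 11 (E)-4-chloro-3-methylbut-2-en-1-yl acetate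
Product: 13 (2E,6Z,10E,13R)-13-hydroxy-3,7,11,15-tetramethyl-5-(phenylsulfonyl)hexadeca-2,6,10,14-tetraen-1-yl acetate (both C5 epimers), via dilithio dianion 12 (not isolated)
Conditions: nBuLi (2.1 equiv), THF–DMPU, −78 °C; then 11, −78 to −20 °C; aq. NH4Cl
Reagents that add atoms: none
Why: Julia-type α-alkylation of the sulfonyl-stabilised allyl carbanion at the primary allylic chloride forms C4–C5 with the Z-alkene configurationally stable at low temperature; the C5 centre forms unselectively and is erased in step 9.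

Step 8
Reactants: 13 (2E,6Z,10E,13R)-13-hydroxy-3,7,11,15-tetramethyl-5-(phenylsulfonyl)hexadeca-2,6,10,14-tetraen-1-yl acetate; 14 (2-hydroxy-3-methylphenyl)boronic acid
Product: 15 2-[(2E,6Z,10E,13R)-13-hydroxy-3,7,11,15-tetramethyl-5-(phenylsulfonyl)hexadeca-2,6,10,14-tetraen-1-yl]-6-methylphenol (both C5 epimers)
Conditions: Pd(PPh3)4 (5 mol %), K2CO3 (2 equiv), THF–H2O, 40 °C
Reagents that add atoms: none
Why: Suzuki–Miyaura allyl–aryl coupling (ionisation of the primary allylic acetate, transmetalation, reductive elimination at the less hindered allyl terminus) gives the linear E product, while the free secondary allylic alcohol and the sulfone do not ionise under these basic, mild conditions.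

Step 9
Reactants: 15 2-[(2E,6Z,10E,13R)-13-hydroxy-3,7,11,15-tetramethyl-5-(phenylsulfonyl)hexadeca-2,6,10,14-tetraen-1-yl]-6-methylphenol
Product: 17 (2E,6Z,10E,13R)-13-hydroxy-1-(2-hydroxy-3-methylphenyl)-3,7,11,15-tetramethylhexadeca-2,6,10,14-tetraen-5-one, via trilithio trianion 16 (not isolated)
Conditions: LiN(iPr)2 (3.1 equiv), THF–DMPU, −78 °C; Me3SiOOSiMe3 (1.3 equiv), −78 to −40 °C; AcOH quench at −78 °C
Reagents that add atoms: bis(trimethylsilyl) peroxide, C[Si](C)(C)OO[Si](C)(C)C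
Why: Oxidative desulfonylation, in which the α-sulfonyl carbanion is oxygenated at carbon by the silyl peroxide and the α-silyloxy sulfone collapses with loss of sulfinate to the C5 ketone; the cold acidic quench keeps the 2E β,γ-alkene and the 6Z enone in place.

Step 10
Reactants: 17 (2E,6Z,10E,13R)-13-hydroxy-1-(2-hydroxy-3-methylphenyl)-3,7,11,15-tetramethylhexadeca-2,6,10,14-tetraen-5-one
Product: 19 2-[(2E,6Z,10E,13R)-13-hydroxy-3,7,11,15-tetramethyl-5-oxohexadeca-2,6,10,14-tetraen-1-yl]-6-methylbenzene-1,4-diol (target), via quinone 18 (not isolated)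
Conditions: K2[ON(SO3)2] (2.5 equiv), KH2PO4 buffer (pH 6.5), acetone–H2O, 0 °C to rt; then aq. Na2S2O4, Et2O, rt, argon
Reagents that add atoms: potassium nitrosodisulfonate, [K+].[K+].[O]N(S(=O)(=O)[O-])S(=O)(=O)[O-]
Why: Teuber oxidation of the 2,6-dialkylphenol at its free para position gives the p-quinone, which dithionite reduces in the same pot to the hydroquinone without touching the enone or the allylic alcohol.

**Compound list**

1 | nerol, (2Z)-3,7-dimethylocta-2,6-dien-1-ol | CC(C)=CCC/C(C)=C\CO | starting material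
2 | neryl bromide, (2Z)-1-bromo-3,7-dimethylocta-2,6-diene (not isolated) | CC(C)=CCC/C(C)=C\CBr | intermediate
3 | neryl phenyl sulfone | CC(C)=CCC/C(C)=C\CS(=O)(=O)c1ccccc1 | intermediate
4 | (2E,6Z)-2,6-dimethyl-8-(phenylsulfonyl)octa-2,6-dien-1-ol | OC/C(C)=C/CC/C(C)=C\CS(=O)(=O)c1ccccc1 | intermediate
5 | [(2Z,6E)-8-bromo-3,7-dimethylocta-2,6-dien-1-yl]sulfonylbenzene | BrC/C(C)=C/CC/C(C)=C\CS(=O)(=O)c1ccccc1 | intermediate
6 | 2-methylbut-3-yn-2-yl acetate | CC(=O)OC(C)(C)C#C | starting material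
7 | [(E)-3-acetoxy-3-methylbut-1-enyl]zirconocene chloride (not isolated) | CC(=O)OC(C)(C)/C=C/[Zr](Cl)(C1C=CC=C1)C1C=CC=C1 | intermediate
8 | (3E,6E,10Z)-2,6,10-trimethyl-12-(phenylsulfonyl)dodeca-3,6,10-trien-2-yl acetate | CC(=O)OC(C)(C)/C=C/C/C(C)=C/CC/C(C)=C\CS(=O)(=O)c1ccccc1 | intermediate
9 | (4R,6E,10Z)-2,6,10-trimethyl-12-(phenylsulfonyl)dodeca-2,6,10-trien-4-yl acetate | CC(C)=C[C@H](OC(C)=O)C/C(C)=C/CC/C(C)=C\CS(=O)(=O)c1ccccc1 | intermediate
10 | (4R,6E,10Z)-2,6,10-trimethyl-12-(phenylsulfonyl)dodeca-2,6,10-trien-4-ol | CC(C)=C[C@H](O)C/C(C)=C/CC/C(C)=C\CS(=O)(=O)c1ccccc1 | intermediate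
11 | (E)-4-chloro-3-methylbut-2-en-1-yl acetate | CC(=O)OC/C=C(C)/CCl | starting material
12 | O,C-dilithio derivative of 10 (not isolated) | CC(C)=C[C@H](O[Li])C/C(C)=C/CC/C(C)=C\C([Li])S(=O)(=O)c1ccccc1 | intermediate
13 | (2E,6Z,10E,13R)-13-hydroxy-3,7,11,15-tetramethyl-5-(phenylsulfonyl)hexadeca-2,6,10,14-tetraen-1-yl acetate, both C5 epimers | CC(C)=C[C@H](O)C/C(C)=C/CC/C(C)=C\C(C/C(C)=C/COC(C)=O)S(=O)(=O)c1ccccc1 | intermediate
14 | (2-hydroxy-3-methylphenyl)boronic acid | Cc1cccc(B(O)O)c1O | starting material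
15 | 2-[(2E,6Z,10E,13R)-13-hydroxy-3,7,11,15-tetramethyl-5-(phenylsulfonyl)hexadeca-2,6,10,14-tetraen-1-yl]-6-methylphenol, both C5 epimers | CC(C)=C[C@H](O)C/C(C)=C/CC/C(C)=C\C(C/C(C)=C/Cc1cccc(C)c1O)S(=O)(=O)c1ccccc1 | intermediate
16 | O,O,C-trilithio derivative of 15 (not isolated) | CC(C)=C[C@H](O[Li])C/C(C)=C/CC/C(C)=C\C([Li])(C/C(C)=C/Cc1cccc(C)c1O[Li])S(=O)(=O)c1ccccc1 | intermediate
17 | (2E,6Z,10E,13R)-13-hydroxy-1-(2-hydroxy-3-methylphenyl)-3,7,11,15-tetramethylhexadeca-2,6,10,14-tetraen-5-one | CC(C)=C[C@H](O)C/C(C)=C/CC/C(C)=C\C(=O)C/C(C)=C/Cc1cccc(C)c1O | intermediate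
18 | 2-[(2E,6Z,10E,13R)-13-hydroxy-3,7,11,15-tetramethyl-5-oxohexadeca-2,6,10,14-tetraen-1-yl]-6-methylcyclohexa-2,5-diene-1,4-dione (not isolated) | CC(C)=C[C@H](O)C/C(C)=C/CC/C(C)=C\C(=O)C/C(C)=C/CC1=CC(=O)C=C(C)C1=O | intermediate
19 | 2-[(2E,6Z,10E,13R)-13-hydroxy-3,7,11,15-tetramethyl-5-oxohexadeca-2,6,10,14-tetraen-1-yl]-6-methylbenzene-1,4-diol | CC(C)=C[C@H](O)C/C(C)=C/CC/C(C)=C\C(=O)C/C(C)=C/Cc1cc(O)cc(C)c1O | target

**Step count and risks**

Total step count: 10. Longest linear sequence: 10 (6, 11 and 14 are bought).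

Steps most likely to fail:

Step 5 (the new enantioselective acetoxy shift; rate, hand and level of induction are untested, and the doubly allylic C12 methylene could divert palladium). The fallback uses known chemistry, sets out from 8 and comes back at 10, so step 6 is skipped. iBu2AlH (CH2Cl2, −78 °C) removes the acetyl group of 8 to give the tertiary allylic alcohol (3E,6E,10Z)-2,6,10-trimethyl-12-(phenylsulfonyl)dodeca-3,6,10-trien-2-ol F1. Buffered pyridinium chlorochromate ([C5H5NH][CrO3Cl], NaOAc, CH2Cl2) then effects the Babler–Dauben oxidative 1,3-transposition to the enone (6E,10Z)-2,6,10-trimethyl-12-(phenylsulfonyl)dodeca-2,6,10-trien-4-one F2. Corey–Bakshi–Shibata reduction with (S)-2-methyl-oxazaborolidine and catecholborane (toluene, −78 °C) gives 10 with the 4R configuration (alkenyl as the large group).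

Step 8 (allyl–aryl coupling in the presence of a free phenol, a free allylic alcohol and an allylic sulfone; protodeboronation of 14). The fallback brings the arene in on the electrophile instead; it sets out from 10 and comes back at 15. Commercial 2-allyl-6-methylphenol is silylated (tBuMe2SiCl, imidazole) to tert-butyl(2-allyl-6-methylphenoxy)dimethylsilane F3. Cross-metathesis with methacrolein (second-generation Hoveyda–Grubbs catalyst, [RuCl2(H2IMes)(=CH-C6H4-2-OiPr)], CH2Cl2, 40 °C) gives (E)-4-[2-(tert-butyldimethylsilyloxy)-3-methylphenyl]-2-methylbut-2-enal F4. Reduction with NaBH4 and CeCl3·7H2O gives (E)-4-[2-(tert-butyldimethylsilyloxy)-3-methylphenyl]-2-methylbut-2-en-1-ol F5, and CBr4/PPh3 converts this into [2-[(E)-4-bromo-3-methylbut-2-enyl]-6-methylphenoxy](tert-butyl)dimethylsilane F6. The dianion 12 of 10 (nBuLi, THF–DMPU, −78 °C) is alkylated with F6 to give the silyl ether of 15, tert-butyl{2-[(2E,6Z,10E,13R)-13-hydroxy-3,7,11,15-tetramethyl-5-(phenylsulfonyl)hexadeca-2,6,10,14-tetraenyl]-6-methylphenoxy}dimethylsilane F7. Bu4NF buffered with AcOH (THF, 0 °C) then releases 15.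

Step 9 (carbanion oxygenation on a trianion; competing attack of the peroxide on the phenoxide, and base sensitivity of the skipped dienone). The fallback masks both hydroxyl groups so that a single carbanion is oxygenated; it sets out from 15 and comes back at 17. Et3SiCl and imidazole give the bis(triethylsilyl) ether of 15, F8. LiN(iPr)2 (1.1 equiv, THF, −78 °C) gives its C5-lithio derivative F9, and bis(trimethylsilyl) peroxide followed by a cold AcOH quench gives the bis(triethylsilyl) ether of 17, F10. HF·pyridine buffered with pyridine (THF, 0 °C) removes both silyl groups to give 17.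

**Further compounds**

F1 | step 5 | (3E,6E,10Z)-2,6,10-trimethyl-12-(phenylsulfonyl)dodeca-3,6,10-trien-2-ol | CC(C)(O)/C=C/C/C(C)=C/CC/C(C)=C\CS(=O)(=O)c1ccccc1
F2 | step 5 | (6E,10Z)-2,6,10-trimethyl-12-(phenylsulfonyl)dodeca-2,6,10-trien-4-one | CC(C)=CC(=O)C/C(C)=C/CC/C(C)=C\CS(=O)(=O)c1ccccc1
F3 | step 8 | tert-butyl(2-allyl-6-methylphenoxy)dimethylsilane | C=CCc1cccc(C)c1O[Si](C)(C)C(C)(C)C
F4 | step 8 | (E)-4-[2-(tert-butyldimethylsilyloxy)-3-methylphenyl]-2-methylbut-2-enal | O=C/C(C)=C/Cc1cccc(C)c1O[Si](C)(C)C(C)(C)C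
F5 | step 8 | (E)-4-[2-(tert-butyldimethylsilyloxy)-3-methylphenyl]-2-methylbut-2-en-1-ol | OC/C(C)=C/Cc1cccc(C)c1O[Si](C)(C)C(C)(C)C
F6 | step 8 | [2-[(E)-4-bromo-3-methylbut-2-enyl]-6-methylphenoxy](tert-butyl)dimethylsilane | BrC/C(C)=C/Cc1cccc(C)c1O[Si](C)(C)C(C)(C)C
F7 | step 8 | tert-butyl{2-[(2E,6Z,10E,13R)-13-hydroxy-3,7,11,15-tetramethyl-5-(phenylsulfonyl)hexadeca-2,6,10,14-tetraenyl]-6-methylphenoxy}dimethylsilane | CC(C)=C[C@H](O)C/C(C)=C/CC/C(C)=C\C(C/C(C)=C/Cc1cccc(C)c1O[Si](C)(C)C(C)(C)C)S(=O)(=O)c1ccccc1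
F8 | step 9 | bis(triethylsilyl) ether of 15 | CC(C)=C[C@H](O[Si](CC)(CC)CC)C/C(C)=C/CC/C(C)=C\C(C/C(C)=C/Cc1cccc(C)c1O[Si](CC)(CC)CC)S(=O)(=O)c1ccccc1
F9 | step 9 | C5-lithio derivative of F8 | CC(C)=C[C@H](O[Si](CC)(CC)CC)C/C(C)=C/CC/C(C)=C\C([Li])(C/C(C)=C/Cc1cccc(C)c1O[Si](CC)(CC)CC)S(=O)(=O)c1ccccc1
F10 | step 9 | bis(triethylsilyl) ether of 17 | CC(C)=C[C@H](O[Si](CC)(CC)CC)C/C(C)=C/CC/C(C)=C\C(=O)C/C(C)=C/Cc1cccc(C)c1O[Si](CC)(CC)CC
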